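**Strategy**

Everything rests on the acyloin hidden in the carbocycle of the 6H-isochromene-6,8-dione core (isochromene numbering): ketone C8 beside the oxygenated quaternary C7. Disconnecting C7–C8 as an intramolecular crossed aldehyde–ketone benzoin leads to a monocyclic precursor, a 2-methyl-3,4-dihydro-2H-pyran-5-carbaldehyde (C8 aldehyde on C8a) carrying a 2,3-dioxobutylidene chain on C4a. A chiral triazolylidene turns the C8 aldehyde into an acyl anion that attacks the C7 ketone, closing the six-membered ring and setting C7 under catalyst control in one operation. The precursor comes from (R)-pent-4-yn-2-ol, which supplies C3, by acetylide acylation, enol etherification with bromomalonaldehyde and reductive alkyne cyclisation; oleoylation ends the route.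

Key step: step 5

Remark: the isochromene numbering of the target (O2, C1, C3, C4, C4a, C5, C6, C7, C8, C8a) is used for the corresponding atoms of every intermediate.
Remark: (R)-pent-4-yn-2-ol is taken as commercial; it is otherwise one step from (R)-propylene oxide and lithium acetylide.
Remark: the sense of induction of the aminoindanol triazolium in step 5 is assigned by analogy only; both antipodes of the precatalyst are available, and the one that delivers the (7R) alcohol is the one to be used.

**Route**

Step 1
Reactants: 1 (R)-pent-4-yn-2-ol; 2 methyl 2,2-dimethoxypropanoate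
Product: 3 (R)-7-hydroxy-2,2-dimethoxyoct-4-yn-3-one
Conditions: n-BuLi (2.1 equiv), THF, −78 °C; then 2 (1.5 equiv), −78 °C; AcOH quench at −78 °C
Reagents that add atoms: methyl 2,2-dimethoxypropanoate (2), COC(=O)C(C)(OC)OC
Why: The lithium acetylide of the O,C-dilithiated alkynol attacks the ester, which has no α-hydrogens, and the chelated tetrahedral adduct of the α,α-dimethoxy ester should persist until the cold quench so that over-addition is avoided (acylation of a lithium acetylide to an ynone); the C3 stereocentre is carried through unchanged.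

Step 2
Reactants: 3 (R)-7-hydroxy-2,2-dimethoxyoct-4-yn-3-one; 4 2-bromomalonaldehyde
Product: 5 (Z)-2-bromo-3-{[(2R)-7,7-dimethoxy-6-oxooct-4-yn-2-yl]oxy}prop-2-enal
Conditions: 4 (1.5 equiv), TsOH·H2O (5 mol%), cyclohexane–toluene, reflux, Dean–Stark
Reagents that add atoms: 2-bromomalonaldehyde (4), O=CC(Br)C=O
Why: Bromomalonaldehyde is a vinylogous acid that is O-alkylated by the secondary alcohol under acid catalysis with azeotropic removal of water (enol etherification), the carbinol C–O bond is never broken so (R) is retained, and the Z isomer with formyl anti to alkoxy is the thermodynamic one.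

Step 3
Reactants: 5 (Z)-2-bromo-3-{[(2R)-7,7-dimethoxy-6-oxooct-4-yn-2-yl]oxy}prop-2-enal
Product: 6 (2R,4E)-4-(3,3-dimethoxy-2-oxobutylidene)-2-methyl-3,4-dihydro-2H-pyran-5-carbaldehyde
Conditions: Pd(OAc)2 (5 mol%), PPh3 (10 mol%), HCO2Na (1.5 equiv), Bu4NCl, DMF, 60 °C
Reagents that add atoms: none
Why: Zerovalent palladium formed in situ inserts into the C8a–Br bond, the vinylpalladium adds syn across the tethered alkyne in the 6-exo-dig mode to forge C8a–C4a and close the dihydropyran, and formate delivers hydride to the resulting C5 vinylpalladium (reductive Heck-type cyclisation with hydride capture), the syn addition placing C6 trans to C8a (E).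

Step 4
Reactants: 6 (2R,4E)-4-(3,3-dimethoxy-2-oxobutylidene)-2-methyl-3,4-dihydro-2H-pyran-5-carbaldehyde
Product: 7 (2R,4E)-4-(2,3-dioxobutylidene)-2-methyl-3,4-dihydro-2H-pyran-5-carbaldehyde
Conditions: TFA–H2O (9:1), CH2Cl2, 0 °C to rt
Reagents that add atoms: water, O
Why: Acid hydrolysis of the dimethyl ketal unmasks the C7 ketone, while the push–pull β-alkoxy enal of the pyran is comparatively acid-stable and should reclose if it opens; any acid-induced scrambling of the exocyclic alkene is harmless because step 5 equilibrates it anyway.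

Step 5
Reactants: 7 (2R,4E)-4-(2,3-dioxobutylidene)-2-methyl-3,4-dihydro-2H-pyran-5-carbaldehyde
Product: 9 (3R,7R)-7-hydroxy-3,7-dimethyl-3,4-dihydro-6H-isochromene-6,8(7H)-dione, via Z-configured trione aldehyde 8 (not isolated)
Conditions: (5aR,10bS)-2-(pentafluorophenyl)-5a,10b-dihydro-4H,6H-indeno[2,1-b][1,2,4]triazolo[4,3-d][1,4]oxazin-2-ium tetrafluoroborate (15 mol%), DABCO (30 mol%), 4 Å MS, toluene (0.02 M), 25 °C
Reagents that add atoms: none
Why: DABCO frees the triazolylidene, which adds to the C8 aldehyde and after proton transfer gives an acyl anion equivalent whose C8 attacks the C7 ketone of the 1,2-dione; proton transfer and loss of the carbene then release the tertiary α-ketol. The closest known reaction type is the enantioselective intramolecular crossed aldehyde–ketone benzoin cyclisation with aminoindanol-derived triazolium salts. The carbocycle closes in a 6-(enolexo)-exo-trig mode, C8 attacking the exocyclic C7=O. The new C7 stereocentre is set by the catalyst, whose indane wall shields one face of the acyl anion equivalent so that one face of the C7 carbonyl is presented, the remote C3 methyl being expected to exert little bias. Only the Z alkene isomer 8 can cyclise, and E and Z should interconvert by reversible conjugate addition of DABCO or the carbene at C1, which removes the C4a=C5 double-bond character, so that the E isomer drains through 8. C7 is preferred over C6 because C6 is a doubly vinylogous ester carbonyl deactivated by O2 and its attack would give a five-membered ring, while the homoenolate pathway through C1 would need a bridged ring with bridgehead alkenes and is further disfavoured by the N-pentafluorophenyl group.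

Step 6
Reactants: 9 (3R,7R)-7-hydroxy-3,7-dimethyl-3,4-dihydro-6H-isochromene-6,8(7H)-dione; 10 oleoyl chloride
Product: 11 (3R,7R)-3,7-dimethyl-6,8-dioxo-3,4,7,8-tetrahydro-6H-isochromen-7-yl (9Z)-octadec-9-enoate
Conditions: 10 (1.5 equiv), DMAP (0.3 equiv), Et3N (2 equiv), CH2Cl2, 0 °C to rt
Reagents that add atoms: oleoyl chloride (10), CCCCCCCC/C=C\CCCCCCCC(=O)Cl
Why: DMAP-catalysed acylation with the acid chloride should esterify the tertiary α-ketol hydroxyl, as is well precedented for the C7 hydroxyl of azaphilone-type cores, and neither stereocentre nor the cis alkene of the oleoyl chain is touched (nucleophile-catalysed O-acylation).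

**Compound list**

1 | (R)-pent-4-yn-2-ol | C#CC[C@@H](C)O | starting material
2 | methyl 2,2-dimethoxypropanoate | COC(=O)C(C)(OC)OC | starting material
3 | (R)-7-hydroxy-2,2-dimethoxyoct-4-yn-3-one | CC(OC)(OC)C(=O)C#CC[C@@H](C)O | intermediate
4 | 2-bromomalonaldehyde | O=CC(Br)C=O | starting material
5 | (Z)-2-bromo-3-{[(2R)-7,7-dimethoxy-6-oxooct-4-yn-2-yl]oxy}prop-2-enal | CC(OC)(OC)C(=O)C#CC[C@@H](C)O/C=C(\Br)C=O | intermediate
6 | (2R,4E)-4-(3,3-dimethoxy-2-oxobutylidene)-2-methyl-3,4-dihydro-2H-pyran-5-carbaldehyde | O=CC1=CO[C@H](C)C/C1=C\C(=O)C(C)(OC)OC | intermediate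
7 | (2R,4E)-4-(2,3-dioxobutylidene)-2-methyl-3,4-dihydro-2H-pyran-5-carbaldehyde | O=CC1=CO[C@H](C)C/C1=C\C(=O)C(C)=O | intermediate
8 | (2R,4Z)-4-(2,3-dioxobutylidene)-2-methyl-3,4-dihydro-2H-pyran-5-carbaldehyde, formed in the flask in step 5 | O=CC1=CO[C@H](C)C/C1=C/C(=O)C(C)=O | intermediate
9 | (3R,7R)-7-hydroxy-3,7-dimethyl-3,4-dihydro-6H-isochromene-6,8(7H)-dione | O[C@]1(C)C(=O)C=C2C[C@@H](C)OC=C2C1=O | intermediate
10 | oleoyl chloride, (9Z)-octadec-9-enoyl chloride | CCCCCCCC/C=C\CCCCCCCC(=O)Cl | starting material
11 | (3R,7R)-3,7-dimethyl-6,8-dioxo-3,4,7,8-tetrahydro-6H-isochromen-7-yl (9Z)-octadec-9-enoate | CCCCCCCC/C=C\CCCCCCCC(=O)O[C@]1(C)C(=O)C=C2C[C@@H](C)OC=C2C1=O | target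

**Summary**

Total step count: 6. Longest linear sequence: 6 steps (1 → 3 → 5 → 6 → 7 → 9 → 11).

**Steps most likely to fail**

Step 5. The carbene may be diverted into conjugate addition at C1 or into protonation of the homoenolate, the E to Z equilibration may be too slow, or the facial selectivity at C7 may be poor. The fallback sets out from 7 and replaces the acyl anion logic by a reductive carbonyl coupling. SmI2 (2.2 equiv, THF–t-BuOH, −78 °C) should reduce the 1,2-dione to its samarium enediolate, a stage at which the C4a=C5 geometry can relax. C7 of the enediolate should then add to the C8 aldehyde in a pinacol-type closure of the same six-membered ring, giving (3R)-7,8-dihydroxy-3,7-dimethyl-3,4,7,8-tetrahydro-6H-isochromen-6-one F1 as a mixture at C7 and C8. Oxidation of the secondary C8 carbinol with Dess–Martin periodinane (or MnO2) should then give 9 together with its C7 epimer. The two are diastereomers because C3 is fixed, so they should be separable by chromatography, and the route is rejoined at 9.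

Step 3. Hydride capture may outrun carbopalladation (simple loss of bromine), or a palladium hydride may reduce the ynone. The fallback sets out from 3 and forms the C8a–C4a bond by coupling two vinyl halides:
- Hydroiodination of the ynone (NaI, AcOH, rt) should give (4Z,7R)-7-hydroxy-5-iodo-2,2-dimethoxyoct-4-en-3-one F2 by anti addition.
- Enol etherification with 4 under the conditions of step 2 should give (Z)-2-bromo-3-{[(2R,4Z)-4-iodo-7,7-dimethoxy-6-oxooct-4-en-2-yl]oxy}prop-2-enal F3.
- Intramolecular reductive coupling with Ni(cod)2 and PPh3 (zerovalent nickel, DMF, 40 °C) should join C8a and C4a with retention, giving (2R,4Z)-4-(3,3-dimethoxy-2-oxobutylidene)-2-methyl-3,4-dihydro-2H-pyran-5-carbaldehyde F4.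
- Hydrolysis as in step 4 then gives the Z trione aldehyde 8, which enters step 5 directly.

Step 4. The deactivated α-keto ketal may hydrolyse too slowly while the acid opens or degrades the vinylogous formate and the electrophilic trione. The fallback sets out from 1 and carries C7 at the alcohol oxidation level instead of as a ketal:
- The dianion of 1 is acylated with (S)-2-[(tert-butyldimethylsilyl)oxy]-N-methoxy-N-methylpropanamide to give (2S,7R)-2-[(tert-butyldimethylsilyl)oxy]-7-hydroxyoct-4-yn-3-one F5.
- Enol etherification with 4 (PPTS in place of TsOH) should give (Z)-2-bromo-3-{[(2R,7S)-7-[(tert-butyldimethylsilyl)oxy]-6-oxooct-4-yn-2-yl]oxy}prop-2-enal F6.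
- The reductive cyclisation of step 3 should give (2R,4E)-4-{(3S)-3-[(tert-butyldimethylsilyl)oxy]-2-oxobutylidene}-2-methyl-3,4-dihydro-2H-pyran-5-carbaldehyde F7.
- HF·pyridine in THF should free (2R,4E)-4-[(3S)-3-hydroxy-2-oxobutylidene]-2-methyl-3,4-dihydro-2H-pyran-5-carbaldehyde F8.
- Dess–Martin oxidation of the α-ketol under buffered, non-acidic conditions should give 7, where the route is rejoined; the lactate-derived centre is destroyed in this oxidation.

**Further compounds**

F1 | step 5 | (3R)-7,8-dihydroxy-3,7-dimethyl-3,4,7,8-tetrahydro-6H-isochromen-6-one (mixture at C7 and C8) | C[C@@H]1CC2=CC(=O)C(C)(O)C(O)C2=CO1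
F2 | step 3 | (4Z,7R)-7-hydroxy-5-iodo-2,2-dimethoxyoct-4-en-3-one | CC(OC)(OC)C(=O)/C=C(\I)C[C@@H](C)O
F3 | step 3 | (Z)-2-bromo-3-{[(2R,4Z)-4-iodo-7,7-dimethoxy-6-oxooct-4-en-2-yl]oxy}prop-2-enal | CC(OC)(OC)C(=O)/C=C(\I)C[C@@H](C)O/C=C(\Br)C=O
F4 | step 3 | (2R,4Z)-4-(3,3-dimethoxy-2-oxobutylidene)-2-methyl-3,4-dihydro-2H-pyran-5-carbaldehyde | O=CC1=CO[C@H](C)C/C1=C/C(=O)C(C)(OC)OC
F5 | step 4 | (2S,7R)-2-[(tert-butyldimethylsilyl)oxy]-7-hydroxyoct-4-yn-3-one | C[C@H](O[Si](C)(C)C(C)(C)C)C(=O)C#CC[C@@H](C)O
F6 | step 4 | (Z)-2-bromo-3-{[(2R,7S)-7-[(tert-butyldimethylsilyl)oxy]-6-oxooct-4-yn-2-yl]oxy}prop-2-enal | C[C@H](O[Si](C)(C)C(C)(C)C)C(=O)C#CC[C@@H](C)O/C=C(\Br)C=O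
F7 | step 4 | (2R,4E)-4-{(3S)-3-[(tert-butyldimethylsilyl)oxy]-2-oxobutylidene}-2-methyl-3,4-dihydro-2H-pyran-5-carbaldehyde | O=CC1=CO[C@H](C)C/C1=C\C(=O)[C@H](C)O[Si](C)(C)C(C)(C)C
F8 | step 4 | (2R,4E)-4-[(3S)-3-hydroxy-2-oxobutylidene]-2-methyl-3,4-dihydro-2H-pyran-5-carbaldehyde | O=CC1=CO[C@H](C)C/C1=C\C(=O)[C@H](C)O
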